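**Retrosynthetic overview**

- Numbering: ring C is the cyclohexene (C1 quaternary with CH3 and the styryl arm, C2 and C3 CH2, C4(CH3)=C5, C6 bearing the aryl group); coumarin A sits on the styryl arm, coumarin B on C6. Both pyranone rings are cut back to 4-substituted 3-methoxyphenols (ortho-formylation, then ylide lactonisation), and the (E)-C1–CH=CH–aryl bond to an HWE olefination of a C1 carbaldehyde.
- The strategy rests on the C2–C3–C4(CH3)=C5 arm of ring C, which is an isoprene unit. Opening C2–C3 and tying C2 back to C5 turns ring C into a 2-isopropenylcyclobutanol (C2 carbinol, C5 isopropenyl), whose alkoxide re-expands to ring C; the C2 oxygen is then removed (Barton–McCombie).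
- In that cyclobutane C1 and C6 are the two carbons of an (E)-α-methylstyrene. The four-membered ring therefore comes from a [2+2] of isopropenylketene with the dimethyl acetal of (E)-3-aryl-2-methylpropenal, the E geometry placing aryl cis to CH3. The absolute configuration is fixed by separating diastereomeric (1S)-camphanates of the cyclobutanol.
- Ring order: cyclobutane (step 4), ring C by ring expansion (step 7), pyranone rings of A and B together (step 16).

Key step: step 7

Assumption: the configurations at C5 of the cyclobutanes and at the carbinol carbon C2 are drawn as the sterically expected epimers. Neither reaches the target (C5 becomes trigonal in the ring expansion, C2 is reduced to CH2), and the other epimers would follow the same steps. The racemic cyclobutanone is written with the SMILES of the enantiomer that is carried on.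

**Route**

Step 1
Reactants: 1 4-hydroxy-2-methoxybenzaldehyde
Product: 2 2-methoxy-4-(methoxymethoxy)benzaldehyde
Conditions: MOMCl, i-Pr2NEt, CH2Cl2, 0 °C → rt
Reagents that add atoms: chloromethyl methyl ether, COCCl
Why: Williamson-type O-alkylation of the phenol (MOM protection) masks the acidic OH, which would otherwise quench the ylide, the ketene and the later bases, as an ether that tolerates base, hydride and radical conditions and still donates into the ring.

Step 2
Reactants: 2 2-methoxy-4-(methoxymethoxy)benzaldehyde; 3 2-(triphenylphosphoranylidene)propanal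
Product: 4 (2E)-3-[2-methoxy-4-(methoxymethoxy)phenyl]-2-methylprop-2-enal
Conditions: toluene, 110 °C
Reagents that add atoms: none
Why: Wittig olefination with the stabilised formyl ylide is under thermodynamic control and should give the E enal (aryl trans to CHO, hence cis to CH3), the geometry that later becomes the aryl-cis-methyl relation at C6/C1.

Step 3
Reactants: 4 (2E)-3-[2-methoxy-4-(methoxymethoxy)phenyl]-2-methylprop-2-enal
Product: 5 (E)-1-(3,3-dimethoxy-2-methylprop-1-en-1-yl)-2-methoxy-4-(methoxymethoxy)benzene
Conditions: HC(OMe)3, PPTS (cat.), MeOH, rt; Et3N quench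
Reagents that add atoms: trimethyl orthoformate, COC(OC)OC; methanol, CO
Why: Acid-catalysed acetalisation with orthoformate as dehydrating agent removes the conjugating carbonyl so that the alkene becomes a donor-substituted styrene able to react with a ketene, and the weak acid PPTS in methanol at room temperature should not exchange the aryl MOM ether.

Step 4
Reactants: 5 (E)-1-(3,3-dimethoxy-2-methylprop-1-en-1-yl)-2-methoxy-4-(methoxymethoxy)benzene; 6 3-methylbut-2-enoyl chloride
Product: 8 racemic 2-(dimethoxymethyl)-3-[2-methoxy-4-(methoxymethoxy)phenyl]-2-methyl-4-(prop-1-en-2-yl)cyclobutan-1-one (aryl cis to the 2-methyl group; isopropenyl trans to aryl), via isopropenylketene 7 (not isolated)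
Conditions: Et3N (excess), toluene, 80 °C, slow addition of 6 (3 equiv) by syringe pump
Reagents that add atoms: none
Why: 1,4-Dehydrochlorination gives the vinylketene, whose carbonyl carbon bonds to the alkene carbon carrying CH3 and CH(OMe)2 while positive charge builds up at the benzylic carbon stabilised by the ortho-OMe and para-OMOM groups (thermal ketene–alkene [2+2] cycloaddition, suprafacial on the alkene), so that the E geometry is transferred as aryl cis to methyl and the isopropenyl-bearing α-carbon should settle trans to aryl under the amine.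

Step 5
Reactants: 8 racemic 2-(dimethoxymethyl)-3-[2-methoxy-4-(methoxymethoxy)phenyl]-2-methyl-4-(prop-1-en-2-yl)cyclobutan-1-one
Product: 10 2-(dimethoxymethyl)-3-[2-methoxy-4-(methoxymethoxy)phenyl]-2-methyl-4-(prop-1-en-2-yl)cyclobutyl (1S,4R)-4,7,7-trimethyl-3-oxo-2-oxabicyclo[2.2.1]heptane-1-carboxylate (single diastereomer whose cyclobutane has the C1/C6 configuration of the target; ester oxygen cis to isopropenyl), via lithium cyclobutanolate 9 (not isolated)
Conditions: LiBH(s-Bu)3, THF, −78 °C; then (1S)-(−)-camphanic chloride, DMAP (cat.), −78 °C → rt; chromatographic separation of the two diastereomers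
Reagents that add atoms: (1S)-(−)-camphanic chloride, ClC(=O)[C@@]12CC[C@@](C)(C(=O)O1)C2(C)C
Why: Hydride should add to the carbonyl face flanked by C1–CH3 and C5–H and the lithium alkoxide is acylated in the same flask (reductive acylation), so that the racemate becomes two diastereomeric camphanates whose separation (classical resolution, assignment by crystallography of the ester) fixes the absolute configuration at the later C1 and C6.

Step 6
Reactants: 10 cyclobutyl (1S)-camphanate
Product: 11 2-(dimethoxymethyl)-3-[2-methoxy-4-(methoxymethoxy)phenyl]-2-methyl-4-(prop-1-en-2-yl)cyclobutan-1-ol (single enantiomer; aryl cis to the 2-methyl group; OH cis to isopropenyl and to CH(OMe)2)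
Conditions: LiAlH4, THF, 0 °C; then H2O/NaOH
Reagents that add atoms: none
Why: Hydride reduction of the hindered ester (and of the lactone of the auxiliary) releases the cyclobutanol without touching any stereocentre, LiAlH4 being inert toward the acetal, the MOM ether and the isolated alkene.

Step 7
Reactants: 11 2-(dimethoxymethyl)-3-[2-methoxy-4-(methoxymethoxy)phenyl]-2-methyl-4-(prop-1-en-2-yl)cyclobutan-1-ol
Product: 13 2-(dimethoxymethyl)-3-[2-methoxy-4-(methoxymethoxy)phenyl]-2,5-dimethylcyclohex-4-en-1-ol (aryl cis to the 2-methyl group; OH cis to that methyl group), via potassium cyclobutanolate 12 (not isolated)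
Conditions: KH (2 equiv, oil-free), THF, 0 °C → 66 °C; then H2O
Reagents that add atoms: none
Why: KH converts the carbinol into the potassium alkoxide 12, whose oxyanion on C2 weakens the strained C2–C5 ring bond, so that this bond breaks (as a concerted [1,3] shift or by heterolysis to a C2 aldehyde tethered to a 2-methylallyl anion over C5–C4–C3) and C2 bonds to the isopropenyl terminus C3, which forms C2–C3 and the C4=C5 alkene. The closest known reaction type is the alkoxide-accelerated vinylcyclobutane-to-cyclohexene rearrangement of 2-vinylcyclobutanols obtained from vinylketene–alkene cycloadducts. Ring C closes by expansion of the four-membered ring, formally a 6-exo-trig addition of the allyl terminus C3 to the carbonyl carbon C2, driven by release of cyclobutane strain. The only new stereocentre is the carbinol carbon C2, expected with oxygen pseudo-equatorial and cis to the C1 methyl group under control of the chair-like closure but irrelevant because C2 becomes CH2 in step 9, while C1 (quaternary) and C6 (no bond to it is broken) keep the aryl-cis-methyl relation and the absolute configuration fixed in step 5. The step needs cleavage of C2–C5 in preference to C2–C1, which is secured because only C5 gives an allyl-stabilised carbanion, and recombination at C3 in preference to C5, which is secured by the strain of the four-membered ring. Loss of the opened anion by β-scission of the C6–C1 bond or by protonation is countered by running the reaction as a contact ion pair in THF without crown ether or HMPA and by the quaternary C1, which holds C2 close to C3.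

Step 8
Reactants: 13 2-(dimethoxymethyl)-3-[2-methoxy-4-(methoxymethoxy)phenyl]-2,5-dimethylcyclohex-4-en-1-ol
Product: 15 O-{2-(dimethoxymethyl)-3-[2-methoxy-4-(methoxymethoxy)phenyl]-2,5-dimethylcyclohex-4-en-1-yl} S-methyl carbonodithioate, via sodium xanthate 14 (not isolated)
Conditions: NaH, imidazole (cat.), THF, 0 °C; CS2; then MeI, rt
Reagents that add atoms: carbon disulfide, S=C=S; iodomethane, CI
Why: Xanthate formation (addition of the sodium alkoxide to CS2, then S-methylation) turns the hindered secondary alcohol into a radical-cleavable thiocarbonyl derivative under basic conditions that leave acetal, MOM ether and alkene alone.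

Step 9
Reactants: 15 S-methyl xanthate
Product: 16 1-[6-(dimethoxymethyl)-3,6-dimethylcyclohex-2-en-1-yl]-2-methoxy-4-(methoxymethoxy)benzene (aryl cis to the 6-methyl group)
Conditions: Bu3SnH, AIBN (cat.), toluene, 100 °C
Reagents that add atoms: none
Why: In the Barton–McCombie deoxygenation the tin radical adds to C=S, the secondary C2 radical is released by β-scission and is reduced by Bu3SnH, which turns C2 into the CH2 of the target while the adjacent quaternary C1 and the remote C6 are untouched.

Step 10
Reactants: 16 1-[6-(dimethoxymethyl)-3,6-dimethylcyclohex-2-en-1-yl]-2-methoxy-4-(methoxymethoxy)benzene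
Product: 17 2-[2-methoxy-4-(methoxymethoxy)phenyl]-1,4-dimethylcyclohex-3-ene-1-carbaldehyde (aryl cis to the 1-methyl group and trans to CHO)
Conditions: AcOH/THF/H2O, 45 °C
Reagents that add atoms: water, O
Why: Acid-catalysed acetal hydrolysis in aqueous acetic acid frees the non-enolisable α-quaternary aldehyde (C1 cannot epimerise), the dimethyl acetal being far more labile than the formaldehyde-derived aryl MOM acetal.

Step 11
Reactants: 2 2-methoxy-4-(methoxymethoxy)benzaldehyde
Product: 18 [2-methoxy-4-(methoxymethoxy)phenyl]methanol
Conditions: NaBH4, MeOH, 0 °C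
Reagents that add atoms: none
Why: Borohydride reduction of the aromatic aldehyde gives the benzylic alcohol needed for the phosphonate arm.

Step 12
Reactants: 18 [2-methoxy-4-(methoxymethoxy)phenyl]methanol
Product: 21 diethyl [2-methoxy-4-(methoxymethoxy)benzyl]phosphonate, via benzyl mesylate 19 (not isolated), via benzyl bromide 20 (not isolated)
Conditions: MsCl, Et3N, THF, 0 °C; LiBr, rt; filter, concentrate; P(OEt)3, 100 °C
Reagents that add atoms: triethyl phosphite, CCOP(OCC)OCC (methanesulfonyl chloride, CS(=O)(=O)Cl, and lithium bromide, [Li+].[Br-], add atoms only to intermediates 19 and 20)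
Why: Mesylation, displacement by bromide and Michaelis–Arbuzov reaction of the activated benzylic bromide with triethyl phosphite are run without isolating the labile electron-rich benzylic electrophiles and avoid any acid that would cleave the MOM ether.

Step 13
Reactants: 17 2-[2-methoxy-4-(methoxymethoxy)phenyl]-1,4-dimethylcyclohex-3-ene-1-carbaldehyde; 21 diethyl [2-methoxy-4-(methoxymethoxy)benzyl]phosphonate
Product: 23 1-[(E)-2-{2-[2-methoxy-4-(methoxymethoxy)phenyl]-1,4-dimethylcyclohex-3-en-1-yl}ethenyl]-2-methoxy-4-(methoxymethoxy)benzene (C1 R and C6 S; ring aryl cis to the 1-methyl group), via sodium phosphonate carbanion 22 (not isolated)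
Conditions: NaH, 15-crown-5 (cat.), THF, 0 °C (21 first); then 17, 0 °C → rt
Reagents that add atoms: none
Why: Horner–Wadsworth–Emmons olefination of the hindered aldehyde with the semi-stabilised benzylic phosphonate anion is reversible up to the elimination and should give the E alkene, and the base finds no epimerisable centre (C1 quaternary, C6 not acidified).

Step 14
Reactants: 23 bis-MOM ether
Product: 24 4-[(E)-2-{2-(4-hydroxy-2-methoxyphenyl)-1,4-dimethylcyclohex-3-en-1-yl}ethenyl]-3-methoxyphenol (C1 R and C6 S)
Conditions: TsOH·H2O (cat.), MeOH, rt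
Reagents that add atoms: none
Why: Acid-catalysed transacetalisation to methanol removes both aryl MOM groups at room temperature, which should be mild enough to leave the styrene, the ring alkene and the methyl ethers intact.

Step 15
Reactants: 24 bis-phenol
Product: 25 2-hydroxy-5-[6-{(E)-2-(5-formyl-4-hydroxy-2-methoxyphenyl)ethenyl}-3,6-dimethylcyclohex-2-en-1-yl]-4-methoxybenzaldehyde (C1 R and C6 S)
Conditions: MgCl2, Et3N, (CH2O)n, MeCN, 80 °C
Reagents that add atoms: paraformaldehyde (formaldehyde), C=O
Why: Magnesium-phenoxide-directed ortho-formylation delivers formaldehyde only ortho to each OH, and of the two ortho sites the one para to OCH3 and free of a flanking substituent should react, which is the carbon that becomes C4a of each coumarin.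

Step 16
Reactants: 25 bis-salicylaldehyde
Product: 27 7-methoxy-6-[(1S,6R)-6-[(E)-2-(7-methoxy-2-oxo-2H-chromen-6-yl)ethenyl]-3,6-dimethylcyclohex-2-en-1-yl]-2H-chromen-2-one (CNP0415737.1), via bis(acyl ylide) ester 26 (not isolated)
Conditions: Ph3P=C=C=O (2.5 equiv), toluene, 100 °C
Reagents that add atoms: (triphenylphosphoranylidene)ketene, O=C=C=P(c1ccccc1)(c1ccccc1)c1ccccc1
Why: Each phenol adds to the ketene-type ylide to give an aryl (triphenylphosphoranylidene)acetate whose intramolecular Wittig reaction with the ortho aldehyde can only form the cis alkene of the lactone, so both coumarin rings close at a temperature well below that at which the 1,5-diene around C1–C6 could undergo a Cope rearrangement.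

**Compound list**

1 | 4-hydroxy-2-methoxybenzaldehyde | COc1cc(O)ccc1C=O | starting material
2 | 2-methoxy-4-(methoxymethoxy)benzaldehyde | COCOc1ccc(C=O)c(OC)c1 | intermediate
3 | 2-(triphenylphosphoranylidene)propanal | CC(C=O)=P(c1ccccc1)(c1ccccc1)c1ccccc1 | starting material
4 | (2E)-3-[2-methoxy-4-(methoxymethoxy)phenyl]-2-methylprop-2-enal | COCOc1ccc(/C=C(\C)C=O)c(OC)c1 | intermediate
5 | (E)-1-(3,3-dimethoxy-2-methylprop-1-en-1-yl)-2-methoxy-4-(methoxymethoxy)benzene | COCOc1ccc(/C=C(\C)C(OC)OC)c(OC)c1 | intermediate
6 | 3-methylbut-2-enoyl chloride | CC(C)=CC(=O)Cl | starting material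
7 | isopropenylketene (3-methylbuta-1,3-dien-1-one), not isolated | CC(=C)C=C=O | intermediate
8 | racemic 2-(dimethoxymethyl)-3-[2-methoxy-4-(methoxymethoxy)phenyl]-2-methyl-4-(prop-1-en-2-yl)cyclobutan-1-one; aryl cis to 2-CH3, isopropenyl trans to aryl; SMILES of the enantiomer carried on | COC(OC)[C@@]1(C)C(=O)[C@@H](C(C)=C)[C@@H]1c1ccc(OCOC)cc1OC | intermediate
9 | lithium alkoxide of the cyclobutanol (racemic; O cis to isopropenyl), not isolated | COC(OC)[C@@]1(C)[C@@H]([O-])[C@@H](C(C)=C)[C@@H]1c1ccc(OCOC)cc1OC.[Li+] | intermediate
10 | (1S)-camphanate of the cyclobutanol, single diastereomer | COC(OC)[C@@]1(C)[C@@H](OC(=O)[C@@]23CC[C@@](C)(C(=O)O2)C3(C)C)[C@@H](C(C)=C)[C@@H]1c1ccc(OCOC)cc1OC | intermediate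
11 | 2-(dimethoxymethyl)-3-[2-methoxy-4-(methoxymethoxy)phenyl]-2-methyl-4-(prop-1-en-2-yl)cyclobutan-1-ol, single enantiomer; aryl cis to 2-CH3, OH cis to isopropenyl | COC(OC)[C@@]1(C)[C@@H](O)[C@@H](C(C)=C)[C@@H]1c1ccc(OCOC)cc1OC | intermediate
12 | potassium alkoxide of 11, not isolated | COC(OC)[C@@]1(C)[C@@H]([O-])[C@@H](C(C)=C)[C@@H]1c1ccc(OCOC)cc1OC.[K+] | intermediate
13 | 2-(dimethoxymethyl)-3-[2-methoxy-4-(methoxymethoxy)phenyl]-2,5-dimethylcyclohex-4-en-1-ol; aryl cis to 2-CH3, OH cis to 2-CH3 | COC(OC)[C@@]1(C)[C@H](O)CC(C)=C[C@@H]1c1ccc(OCOC)cc1OC | intermediate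
14 | sodium O-cyclohexenyl dithiocarbonate of 13, not isolated | COC(OC)[C@@]1(C)[C@H](OC(=S)[S-])CC(C)=C[C@@H]1c1ccc(OCOC)cc1OC.[Na+] | intermediate
15 | O-{2-(dimethoxymethyl)-3-[2-methoxy-4-(methoxymethoxy)phenyl]-2,5-dimethylcyclohex-4-en-1-yl} S-methyl carbonodithioate | COC(OC)[C@@]1(C)[C@H](OC(=S)SC)CC(C)=C[C@@H]1c1ccc(OCOC)cc1OC | intermediate
16 | 1-[6-(dimethoxymethyl)-3,6-dimethylcyclohex-2-en-1-yl]-2-methoxy-4-(methoxymethoxy)benzene; aryl cis to 6-CH3 | COC(OC)[C@@]1(C)CCC(C)=C[C@@H]1c1ccc(OCOC)cc1OC | intermediate
17 | 2-[2-methoxy-4-(methoxymethoxy)phenyl]-1,4-dimethylcyclohex-3-ene-1-carbaldehyde; aryl cis to 1-CH3 | O=C[C@@]1(C)CCC(C)=C[C@@H]1c1ccc(OCOC)cc1OC | intermediate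
18 | [2-methoxy-4-(methoxymethoxy)phenyl]methanol | COCOc1ccc(CO)c(OC)c1 | intermediate
19 | 2-methoxy-4-(methoxymethoxy)benzyl methanesulfonate, not isolated | COCOc1ccc(COS(C)(=O)=O)c(OC)c1 | intermediate
20 | 1-(bromomethyl)-2-methoxy-4-(methoxymethoxy)benzene, not isolated | COCOc1ccc(CBr)c(OC)c1 | intermediate
21 | diethyl [2-methoxy-4-(methoxymethoxy)benzyl]phosphonate | CCOP(=O)(Cc1ccc(OCOC)cc1OC)OCC | intermediate
22 | sodium salt of the benzylic carbanion of 21, not isolated | CCOP(=O)([CH-]c1ccc(OCOC)cc1OC)OCC.[Na+] | intermediate
23 | 1-[(E)-2-{2-[2-methoxy-4-(methoxymethoxy)phenyl]-1,4-dimethylcyclohex-3-en-1-yl}ethenyl]-2-methoxy-4-(methoxymethoxy)benzene; C1 R, C6 S | COCOc1ccc(/C=C/[C@@]2(C)CCC(C)=C[C@@H]2c2ccc(OCOC)cc2OC)c(OC)c1 | intermediate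
24 | 4-[(E)-2-{2-(4-hydroxy-2-methoxyphenyl)-1,4-dimethylcyclohex-3-en-1-yl}ethenyl]-3-methoxyphenol; C1 R, C6 S | COc1cc(O)ccc1/C=C/[C@@]1(C)CCC(C)=C[C@@H]1c1ccc(O)cc1OC | intermediate
25 | 2-hydroxy-5-[6-{(E)-2-(5-formyl-4-hydroxy-2-methoxyphenyl)ethenyl}-3,6-dimethylcyclohex-2-en-1-yl]-4-methoxybenzaldehyde; C1 R, C6 S | COc1cc(O)c(C=O)cc1/C=C/[C@@]1(C)CCC(C)=C[C@@H]1c1cc(C=O)c(O)cc1OC | intermediate
26 | bis[(triphenylphosphoranylidene)acetate] ester of 25, not isolated | COc1cc(OC(=O)C=P(c2ccccc2)(c2ccccc2)c2ccccc2)c(C=O)cc1/C=C/[C@@]1(C)CCC(C)=C[C@@H]1c1cc(C=O)c(OC(=O)C=P(c2ccccc2)(c2ccccc2)c2ccccc2)cc1OC | intermediate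
27 | 7-methoxy-6-[(1S,6R)-6-[(E)-2-(7-methoxy-2-oxo-2H-chromen-6-yl)ethenyl]-3,6-dimethylcyclohex-2-en-1-yl]-2H-chromen-2-one (CNP0415737.1) | COc1cc2oc(=O)ccc2cc1/C=C/[C@@]1(C)CCC(C)=C[C@@H]1c1cc2ccc(=O)oc2cc1OC | target

**Step count and risks**

Total step count: 16. Longest linear sequence: 14 steps (steps 1–10 and 13–16, from 1).

Steps most likely to fail:

1. Step 4. The vinylketene may dimerise or polymerise faster than it adds to the hindered, trisubstituted, acetal-bearing styrene, and a long-lived zwitterion could erode the aryl-cis-methyl relation.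

2. Step 7. The ring-opened allyl anion may be lost by β-scission (retro-[2+2] to a 1-aryl-3-methylbuta-1,3-diene and an aldehyde enolate) or by protonation to an acyclic aldehyde before it closes at C3. Fallback (sets out from 11, comes back at 13): oxidation of 11 with Dess–Martin periodinane returns ketone 8, now as the single enantiomer. Irradiation (λ > 300 nm, benzene) should bring about the photochemical 1,3-acyl shift known for β,γ-unsaturated ketones and 2-vinylcyclobutanones: α-cleavage on the allylic side and recombination of the acyl carbon C2 with the allyl terminus C3. This gives the cyclohex-3-enone F1 without any anionic intermediate, and NaBH4 in MeOH then gives 13 (either C2 epimer serves).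

3. Step 5. Acylation of the hindered lithium alkoxide may stall, or the two camphanates may not separate. Fallback (sets out from 8, comes back at 17): 8 is reduced (LiBH(s-Bu)3, aqueous work-up) to racemic 11, and steps 7–10 are run on racemic material to racemic 17. Condensation with (1R,2R)-N,N'-dimethyl-1,2-diphenylethane-1,2-diamine (4 Å molecular sieves, Et2O) gives two diastereomeric imidazolidines, from which the one with the wanted ring configuration, aminal F2, is separated by chromatography or crystallisation. Brief treatment with dilute aqueous HCl in Et2O releases enantiopure 17.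

Further compounds
F1 | step 7 | 2-(dimethoxymethyl)-3-[2-methoxy-4-(methoxymethoxy)phenyl]-2,5-dimethylcyclohex-4-en-1-one (aryl cis to 2-CH3) | COC(OC)[C@@]1(C)C(=O)CC(C)=C[C@@H]1c1ccc(OCOC)cc1OC
F2 | step 5 | (4R,5R)-2-{2-[2-methoxy-4-(methoxymethoxy)phenyl]-1,4-dimethylcyclohex-3-en-1-yl}-1,3-dimethyl-4,5-diphenylimidazolidine (ring configuration as in 17) | CN1[C@H](c2ccccc2)[C@@H](c2ccccc2)N(C)C1[C@@]3(C)CCC(C)=C[C@@H]3c4ccc(OCOC)cc4OC
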